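**Strategy**

Everything rests on closing the cyclohexane last, through the bond between its gem-dimethyl carbon (C2′) and the adjoining ring CH2 (C3′). (S)-Linalool maps onto the target twice: its carbinol carbon becomes chromene C2, its prenyl terminus becomes cyclohexane C1′ and C2′. After the chromene is built, a catalyst-controlled carbonyl-ene reaction with an α-keto ester joins C1′ to carbinol C6′ and leaves an isopropenyl group. The key-step precursor carries this isopropenyl group on C1′ and an aldehyde tosylhydrazone on the three-carbon arm of C6′. Hydrogen-atom transfer makes the tertiary C2′ radical, which adds 6-exo to C3′=N; loss of sulfinate and N2 leaves plain CH2. The step exploits the quaternary CMe2 carbon flanked by an unfunctionalised methylene.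

Key step: step 8

Remark: (S)-(+)-linalool and 2,6-difluoro-4-methylbenzaldehyde are taken as commercial, and the optical purity of the linalool carries through to chromene C2; cyclohexane carbons are numbered C1′ (CH bearing the tether), C2′ (CMe2), C3′–C5′ (CH2) and C6′ (carbinol).

**Route**

Step 1
Reactants: 1 (S)-(+)-linalool; 2 2,6-difluoro-4-methylbenzaldehyde
Product: 3 2-{[(3S)-3,7-dimethylocta-1,6-dien-3-yl]oxy}-6-fluoro-4-methylbenzaldehyde
Conditions: NaH, THF/DMF, 0 °C; then 2, 0 → 25 °C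
Reagents that add atoms: none
Why: Nucleophilic aromatic substitution (SNAr) in which the tertiary alkoxide of 1 displaces one fluoride ortho to the formyl group; the carbinol C–O bond is never broken, so the (S) centre is retained, and the bulky nucleophile and the first alkoxy group should spare the second fluoride.

Step 2
Reactants: 3 2-{[(3S)-3,7-dimethylocta-1,6-dien-3-yl]oxy}-6-fluoro-4-methylbenzaldehyde
Product: 6 2-formyl-5-methyl-3-{[(3S)-3,7-dimethylocta-1,6-dien-3-yl]oxy}phenyl pivalate, via sulfonylethyl aryl ether 4 (not isolated), via sodium phenoxide 5 (not isolated)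
Conditions: MeSO2CH2CH2OH, NaH, DMF, 0 → 25 °C; then PivCl, 0 °C
Reagents that add atoms: 2-(methylsulfonyl)ethanol CS(=O)(=O)CCO (oxygen only); pivaloyl chloride CC(C)(C)C(=O)Cl
Why: SNAr with a hydroxide surrogate, then E1cB loss of methyl vinyl sulfone and O-acylation: the remaining fluoride, still ortho to the formyl group, is displaced by the primary alkoxide, base unveils the phenoxide, and pivaloylation gives an ester that tempers the arene and is removed in the last step.

Step 3
Reactants: 6 2-formyl-5-methyl-3-{[(3S)-3,7-dimethylocta-1,6-dien-3-yl]oxy}phenyl pivalate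
Product: 7 2-ethenyl-5-methyl-3-{[(3S)-3,7-dimethylocta-1,6-dien-3-yl]oxy}phenyl pivalate
Conditions: Ph3PCH3Br, KN(SiMe3)2, THF, 0 °C; then 6, −78 → 0 °C
Reagents that add atoms: methyltriphenylphosphonium bromide C[P+](c1ccccc1)(c1ccccc1)c1ccccc1.[Br-] (CH2)
Why: Wittig methylenation of a non-enolisable aldehyde by the non-stabilised ylide at low temperature, where the hindered aryl pivalate should not be attacked.

Step 4
Reactants: 7 2-ethenyl-5-methyl-3-{[(3S)-3,7-dimethylocta-1,6-dien-3-yl]oxy}phenyl pivalate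
Product: 8 (2S)-2,7-dimethyl-2-(4-methylpent-3-en-1-yl)-2H-chromen-5-yl pivalate
Conditions: second-generation Grubbs catalyst, (H2IMes)(PCy3)Cl2Ru=CHPh (5 mol %), CH2Cl2, 40 °C
Reagents that add atoms: none
Why: Ring-closing metathesis in which the ruthenium carbene loads on the styrene and closes the six-membered pyran ring onto the neighbouring vinyl group with loss of ethene, while the trisubstituted prenyl alkene should stay a spectator and the quaternary centre is untouched.

Step 5
Reactants: 9 [2-(1,3-dioxolan-2-yl)ethyl]magnesium bromide; 10 diethyl oxalate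
Product: 12 ethyl 4-(1,3-dioxolan-2-yl)-2-oxobutanoate, via magnesium hemiketalate 11 (not isolated)
Conditions: 9 added to 10 (2 equiv), THF, −78 °C; aq. NH4Cl
Reagents that add atoms: none
Why: Acylation of a Grignard reagent by an oxalate diester: at −78 °C the tetrahedral magnesium hemiketalate persists until the quench, so only one ester carbonyl is attacked and the α-keto ester results.

Step 6
Reactants: 8 (2S)-2,7-dimethyl-2-(4-methylpent-3-en-1-yl)-2H-chromen-5-yl pivalate; 12 ethyl 4-(1,3-dioxolan-2-yl)-2-oxobutanoate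
Product: 13 ethyl (2R,3S)-2-[2-(1,3-dioxolan-2-yl)ethyl]-2-hydroxy-3-(prop-1-en-2-yl)-5-[(2S)-2,7-dimethyl-5-(pivaloyloxy)-2H-chromen-2-yl]pentanoate
Conditions: [Cu((R,R)-t-Bu-box)](SbF6)2 (15 mol %; t-Bu-box = 2,2′-isopropylidenebis(4-tert-butyl-2-oxazoline)), CH2Cl2, 25 → 40 °C
Reagents that add atoms: none
Why: Catalytic enantioselective carbonyl-ene reaction in which the keto ester is chelated on divalent copper and the prenyl alkene bonds through its less substituted carbon (C1′) to the ketone carbon (C6′) while a methyl hydrogen passes to oxygen, leaving the isopropenyl group; the ligand enantiomer is chosen to expose the Re face of the ketone (2R), and 3S should follow from the transition state that places the C1′ hydrogen between the ester and the alkyl arm of the ketone and the hydrogen-donating methyl over the uncomplexed oxygen lone pair.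

Step 7
Reactants: 13 ethyl (2R,3S)-2-[2-(1,3-dioxolan-2-yl)ethyl]-2-hydroxy-3-(prop-1-en-2-yl)-5-[(2S)-2,7-dimethyl-5-(pivaloyloxy)-2H-chromen-2-yl]pentanoate
Product: 15 ethyl (2R,3S)-2-hydroxy-3-(prop-1-en-2-yl)-2-[(3E)-3-(2-tosylhydrazinylidene)propyl]-5-[(2S)-2,7-dimethyl-5-(pivaloyloxy)-2H-chromen-2-yl]pentanoate, via hydroxy aldehyde 14 (not isolated)
Conditions: 1 M aq. HCl/THF, 25 °C; then TsNHNH2, NaOAc, MeOH, 25 °C
Reagents that add atoms: p-toluenesulfonyl hydrazide Cc1ccc(cc1)S(=O)(=O)NN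
Why: Acetal hydrolysis followed by hydrazone condensation: dilute acid unmasks the aldehyde (in equilibrium with its lactol), which condenses with the sulfonyl hydrazide near neutral pH without touching the ester, the pivalate or the stereocentres.

Step 8
Reactants: 15 ethyl (2R,3S)-2-hydroxy-3-(prop-1-en-2-yl)-2-[(3E)-3-(2-tosylhydrazinylidene)propyl]-5-[(2S)-2,7-dimethyl-5-(pivaloyloxy)-2H-chromen-2-yl]pentanoate
Product: 18 ethyl (1R,2S)-1-hydroxy-3,3-dimethyl-2-{2-[(2S)-2,7-dimethyl-5-(pivaloyloxy)-2H-chromen-2-yl]ethyl}cyclohexane-1-carboxylate, via cyclic tosylhydrazide 16 (not isolated), via alkyl diazene 17 (not isolated)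
Conditions: Fe(acac)3 (30 mol %), PhSiH3 (2.5 equiv), THF/EtOH, 25 °C; then NaOAc, EtOH, 70 °C
Reagents that add atoms: none
Why: An iron hydride formed from Fe(acac)3 and PhSiH3 transfers a hydrogen atom to the terminal CH2 of the isopropenyl group, giving the tertiary C2′ radical, which adds to the carbon of C3′=N; the hydrazinyl radical is reduced and protonated to hydrazide 16, and warming with acetate expels sulfinate to give diazene 17, which loses N2 and leaves C3′ as CH2. The closest known reaction type is the iron-hydride reductive coupling of unactivated olefins with sulfonylhydrazones (olefin hydromethylation with a formaldehyde sulfonylhydrazone, and intramolecular alkene–hydrazone couplings), run here as a ring closure. The cyclohexane closes in the 6-exo-trig mode through a chair with the tether at C1′ equatorial. No new stereocentre survives: C2′ carries two methyl groups, the C3′ centre of 16 is erased on N2 loss, and C1′ and C6′ are not involved. The step needs hydrogen-atom transfer to the isopropenyl group rather than to the chromene C3=C4 bond; the former is a terminal 1,1-disubstituted alkene, the latter an internal cis alkene whose C3 is shielded by quaternary C2, and the 6-exo addition to the electron-poor C=N should outrun reduction of the tertiary radical.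

Step 9
Reactants: 18 ethyl (1R,2S)-1-hydroxy-3,3-dimethyl-2-{2-[(2S)-2,7-dimethyl-5-(pivaloyloxy)-2H-chromen-2-yl]ethyl}cyclohexane-1-carboxylate
Product: 19 (2S)-2-{2-[(1S,2R)-2-hydroxy-2-(hydroxymethyl)-6,6-dimethylcyclohexyl]ethyl}-2,7-dimethyl-2H-chromen-5-ol (CNP0253911.1)
Conditions: LiAlH4, THF, 0 → 25 °C; H2O/NaOH work-up
Reagents that add atoms: none
Why: Hydride reduction in which LiAlH4 converts the α-hydroxy ester into the primary alcohol and cleaves the aryl pivalate in the same operation, leaving the chromene alkene and all three stereocentres untouched.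

**Compound list**

1 | (S)-(+)-linalool, (3S)-3,7-dimethylocta-1,6-dien-3-ol | C=C[C@@](C)(O)CCC=C(C)C | starting material
2 | 2,6-difluoro-4-methylbenzaldehyde | Cc1cc(F)c(C=O)c(F)c1 | starting material
3 | 2-{[(3S)-3,7-dimethylocta-1,6-dien-3-yl]oxy}-6-fluoro-4-methylbenzaldehyde | Cc1cc(F)c(C=O)c(c1)O[C@@](C)(CCC=C(C)C)C=C | intermediate
4 | 2-{[(3S)-3,7-dimethylocta-1,6-dien-3-yl]oxy}-4-methyl-6-[2-(methylsulfonyl)ethoxy]benzaldehyde | Cc1cc(OCCS(C)(=O)=O)c(C=O)c(c1)O[C@@](C)(CCC=C(C)C)C=C | intermediate (not isolated)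
5 | sodium 2-formyl-5-methyl-3-{[(3S)-3,7-dimethylocta-1,6-dien-3-yl]oxy}phenoxide | Cc1cc([O-])c(C=O)c(c1)O[C@@](C)(CCC=C(C)C)C=C.[Na+] | intermediate (not isolated)
6 | 2-formyl-5-methyl-3-{[(3S)-3,7-dimethylocta-1,6-dien-3-yl]oxy}phenyl pivalate | Cc1cc(OC(=O)C(C)(C)C)c(C=O)c(c1)O[C@@](C)(CCC=C(C)C)C=C | intermediate
7 | 2-ethenyl-5-methyl-3-{[(3S)-3,7-dimethylocta-1,6-dien-3-yl]oxy}phenyl pivalate | Cc1cc(OC(=O)C(C)(C)C)c(C=C)c(c1)O[C@@](C)(CCC=C(C)C)C=C | intermediate
8 | (2S)-2,7-dimethyl-2-(4-methylpent-3-en-1-yl)-2H-chromen-5-yl pivalate | Cc1cc(OC(=O)C(C)(C)C)c2c(c1)O[C@@](C)(CCC=C(C)C)C=C2 | intermediate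
9 | [2-(1,3-dioxolan-2-yl)ethyl]magnesium bromide (THF solution) | Br[Mg]CCC1OCCO1 | starting material
10 | diethyl oxalate | CCOC(=O)C(=O)OCC | starting material
11 | bromomagnesium hemiketalate of 12 (ethyl 4-(1,3-dioxolan-2-yl)-2-ethoxy-2-(bromomagnesiooxy)butanoate) | CCOC(=O)C(OCC)(O[Mg]Br)CCC1OCCO1 | intermediate (not isolated)
12 | ethyl 4-(1,3-dioxolan-2-yl)-2-oxobutanoate | CCOC(=O)C(=O)CCC1OCCO1 | intermediate
13 | ethyl (2R,3S)-2-[2-(1,3-dioxolan-2-yl)ethyl]-2-hydroxy-3-(prop-1-en-2-yl)-5-[(2S)-2,7-dimethyl-5-(pivaloyloxy)-2H-chromen-2-yl]pentanoate | Cc1cc(OC(=O)C(C)(C)C)c2c(c1)O[C@@](C)(CC[C@@H](C(C)=C)[C@](O)(CCC3OCCO3)C(=O)OCC)C=C2 | intermediate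
14 | ethyl (2R,3S)-2-hydroxy-2-(3-oxopropyl)-3-(prop-1-en-2-yl)-5-[(2S)-2,7-dimethyl-5-(pivaloyloxy)-2H-chromen-2-yl]pentanoate (in equilibrium with its lactol) | Cc1cc(OC(=O)C(C)(C)C)c2c(c1)O[C@@](C)(CC[C@@H](C(C)=C)[C@](O)(CCC=O)C(=O)OCC)C=C2 | intermediate (not isolated)
15 | ethyl (2R,3S)-2-hydroxy-3-(prop-1-en-2-yl)-2-[(3E)-3-(2-tosylhydrazinylidene)propyl]-5-[(2S)-2,7-dimethyl-5-(pivaloyloxy)-2H-chromen-2-yl]pentanoate | Cc1cc(OC(=O)C(C)(C)C)c2c(c1)O[C@@](C)(CC[C@@H](C(C)=C)[C@](O)(CC/C=N/NS(=O)(=O)c3ccc(C)cc3)C(=O)OCC)C=C2 | intermediate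
16 | ethyl (1R,2S)-1-hydroxy-3,3-dimethyl-4-(2-tosylhydrazinyl)-2-{2-[(2S)-2,7-dimethyl-5-(pivaloyloxy)-2H-chromen-2-yl]ethyl}cyclohexane-1-carboxylate (C4 epimers) | Cc1cc(OC(=O)C(C)(C)C)c2c(c1)O[C@@](C)(CC[C@H]3C(C)(C)C(NNS(=O)(=O)c4ccc(C)cc4)CC[C@]3(O)C(=O)OCC)C=C2 | intermediate (not isolated)
17 | ethyl (1R,2S)-4-diazenyl-1-hydroxy-3,3-dimethyl-2-{2-[(2S)-2,7-dimethyl-5-(pivaloyloxy)-2H-chromen-2-yl]ethyl}cyclohexane-1-carboxylate | Cc1cc(OC(=O)C(C)(C)C)c2c(c1)O[C@@](C)(CC[C@H]3C(C)(C)C(N=N)CC[C@]3(O)C(=O)OCC)C=C2 | intermediate (not isolated)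
18 | ethyl (1R,2S)-1-hydroxy-3,3-dimethyl-2-{2-[(2S)-2,7-dimethyl-5-(pivaloyloxy)-2H-chromen-2-yl]ethyl}cyclohexane-1-carboxylate | Cc1cc(OC(=O)C(C)(C)C)c2c(c1)O[C@@](C)(CC[C@H]3C(C)(C)CCC[C@]3(O)C(=O)OCC)C=C2 | intermediate
19 | (2S)-2-{2-[(1S,2R)-2-hydroxy-2-(hydroxymethyl)-6,6-dimethylcyclohexyl]ethyl}-2,7-dimethyl-2H-chromen-5-ol | Cc1cc(O)c2c(c1)O[C@@](C)(CC[C@H]3C(C)(C)CCC[C@]3(O)CO)C=C2 | target

**Step count**

Total: 9 steps. Longest linear sequence: 8 steps (steps 1–4 and 6–9 from linalool); step 5 prepares the enophile.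

**Steps most likely to fail**

Step 6 (carbonyl-ene reaction). The hindered ketone enophile may turn over slowly with a trisubstituted alkene. The alkene face (C1′) may also be selected incompletely relative to the catalyst-controlled ketone face, giving C1′/C6′ diastereomers that cannot be corrected later. The fallback sets C1′ by catalyst-controlled allylboration and C6′ by ring control; it sets out from 8 and comes back at 19.
- Allylic oxidation of 8 (SeO2 cat., t-BuOOH, CH2Cl2) should give the (E)-allylic alcohol F1.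
- Palladium-catalysed borylation (B2pin2, [Pd(MeCN)4](BF4)2, DMSO/MeOH) should give the (E)-allyl pinacolboronate F2.
- Chiral phosphoric acid (TRIP enantiomer chosen for 1′S) catalysed allylboration of 3-(1,3-dioxolan-2-yl)propanal through a chair transition state should give the anti homoallylic alcohol F3.
- Dess–Martin oxidation should give the ketone F4.
- Acetal hydrolysis and condensation of the aldehyde, which is more reactive than the hindered ketone, with TsNHNH2 should give the keto hydrazone F5.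
- The iron-hydride cyclization with sulfinate and N2 loss, as in step 8, should give the cyclohexanone F6.
- Corey–Chaykovsky epoxidation with dimethylsulfoxonium methylide (Me3S(O)I, NaH, DMSO) should deliver CH2 equatorially, the axial path being blocked by the axial methyl on C2′, to give the spiro-epoxide F7.
- KOH in DMSO/H2O at 100 °C should open the epoxide at CH2 and cleave the pivalate to give 19.

Step 8 (key ring closure). Hydrogen-atom transfer to the chromene C3=C4 bond may compete with transfer to the isopropenyl group, so that the heterocycle is partly reduced. The fallback reduces on purpose and then re-oxidises; it sets out from 15 and comes back at 18. The cyclization is run with excess PhSiH3 until both alkenes have reacted, which should give the chroman ester F8. Dehydrogenation of the chroman with DDQ (1,4-dioxane, 100 °C), a classical entry to 2H-chromenes, should then restore the C3=C4 bond and give 18.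

Step 1 (SNAr). Addition of the tertiary alkoxide to the formyl group and base-induced degradation of the aldehyde may outrun fluoride displacement. The fallback uses a nitrile as the activating group; it sets out from 1 and comes back at 3. The alkoxide of 1 (NaH, THF/DMF) and 2,6-difluoro-4-methylbenzonitrile should give the aryl ether nitrile F9. Reduction with i-Bu2AlH (toluene, −78 °C) and mild aqueous acid work-up should give aldehyde 3.

Further compounds
F1 | step 6 | (2S)-2-[(3E)-5-hydroxy-4-methylpent-3-en-1-yl]-2,7-dimethyl-2H-chromen-5-yl pivalate | Cc1cc(OC(=O)C(C)(C)C)c2c(c1)O[C@@](C)(CC/C=C(\C)CO)C=C2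
F2 | step 6 | (2S)-2,7-dimethyl-2-[(3E)-4-methyl-5-(4,4,5,5-tetramethyl-1,3,2-dioxaborolan-2-yl)pent-3-en-1-yl]-2H-chromen-5-yl pivalate | Cc1cc(OC(=O)C(C)(C)C)c2c(c1)O[C@@](C)(CC/C=C(\C)CB3OC(C)(C)C(C)(C)O3)C=C2
F3 | step 6 | (2S)-2-[(3S,4R)-6-(1,3-dioxolan-2-yl)-4-hydroxy-3-(prop-1-en-2-yl)hexyl]-2,7-dimethyl-2H-chromen-5-yl pivalate | Cc1cc(OC(=O)C(C)(C)C)c2c(c1)O[C@@](C)(CC[C@@H](C(C)=C)[C@H](O)CCC3OCCO3)C=C2
F4 | step 6 | (2S)-2-[(3S)-6-(1,3-dioxolan-2-yl)-4-oxo-3-(prop-1-en-2-yl)hexyl]-2,7-dimethyl-2H-chromen-5-yl pivalate | Cc1cc(OC(=O)C(C)(C)C)c2c(c1)O[C@@](C)(CC[C@@H](C(C)=C)C(=O)CCC3OCCO3)C=C2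
F5 | step 6 | (2S)-2,7-dimethyl-2-[(3S,7E)-4-oxo-3-(prop-1-en-2-yl)-7-(2-tosylhydrazinylidene)heptyl]-2H-chromen-5-yl pivalate | Cc1cc(OC(=O)C(C)(C)C)c2c(c1)O[C@@](C)(CC[C@@H](C(C)=C)C(=O)CC/C=N/NS(=O)(=O)c3ccc(C)cc3)C=C2
F6 | step 6 | (2S)-2-{2-[(1S)-2,2-dimethyl-6-oxocyclohexyl]ethyl}-2,7-dimethyl-2H-chromen-5-yl pivalate | Cc1cc(OC(=O)C(C)(C)C)c2c(c1)O[C@@](C)(CC[C@H]3C(C)(C)CCCC3=O)C=C2
F7 | step 6 | (2S)-2-{2-[(3R,4S)-5,5-dimethyl-1-oxaspiro[2.5]octan-4-yl]ethyl}-2,7-dimethyl-2H-chromen-5-yl pivalate (epoxide oxygen axial, cis to the tether) | Cc1cc(OC(=O)C(C)(C)C)c2c(c1)O[C@@](C)(CC[C@H]3C(C)(C)CCC[C@]34CO4)C=C2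
F8 | step 8 | ethyl (1R,2S)-1-hydroxy-3,3-dimethyl-2-{2-[(2S)-2,7-dimethyl-5-(pivaloyloxy)chroman-2-yl]ethyl}cyclohexane-1-carboxylate | Cc1cc(OC(=O)C(C)(C)C)c2c(c1)O[C@@](C)(CC[C@H]3C(C)(C)CCC[C@]3(O)C(=O)OCC)CC2
F9 | step 1 | 2-{[(3S)-3,7-dimethylocta-1,6-dien-3-yl]oxy}-6-fluoro-4-methylbenzonitrile | Cc1cc(F)c(C#N)c(c1)O[C@@](C)(CCC=C(C)C)C=C
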